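## Analysis of the target

Target 14 is a pentasubstituted benzene. In ring order it carries a formyl group on C1 (aldehyde carbon C7), a 2-acetoxytridecyl chain on C2 (C8H2, C9H(OAc), then an undecyl tail), a free hydroxyl on C3, a methoxy group on C4, the only ring hydrogen on C5 and a second hydroxyl on C6. There is one ring and one stereocentre, C9, of R configuration (the arylmethyl group outranks the undecyl chain). It is remote from every other stereo-element, so only its absolute configuration has to be secured.

The sensitive features are:
- the para-hydroquinone (C3–OH and C6–OH), which is easily oxidised to the quinone;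
- the salicylaldehyde unit (C6–OH next to C7);
- the secondary acetate, which has to be put on while both phenols are masked and must outlive their unmasking.

A free C9 hydroxyl and a free C7 aldehyde cannot coexist, because they would close to a lactol, and this fixes the order of the last steps. The real difficulty is regiochemical: five different substituents sit on one ring, with the two carbon arms on the neighbouring carbons C1 and C2, each flanked by an oxygen.

The strategy rests on three facts:
- C1 is para to the C4 methoxy group, so it is the natural site of electrophilic iodination of a protected methoxyhydroquinone.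
- C2–H is the only hydrogen ortho to that iodide.
- C7 and the C9 oxygen can be tied into a six-membered lactone (O–C7–C1–C2–C8–C9), so an aryl iodide, a terminal epoxide and carbon monoxide can be joined in one palladium relay.

## Retrosynthetic reasoning

Target 14 is traced back to its bis(methoxymethyl) ether 13. No skeletal bond is cut. The phenols are masked because a free hydroquinone would not pass through base, palladium, aluminium amide and hydride chemistry. Acetals are chosen because they resist all of these and fall to anhydrous acid, the one medium in which a secondary acetate is inert. The forward step has to cleave two aryl acetals and leave the ester, the aldehyde and the methyl ether alone.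

Aldehyde 13 is traced to the acetoxy Weinreb amide 12 (change of C7 from amide to aldehyde), and 12 to the hydroxy amide 11 (the C9 O–acyl bond). This order answers the lactol problem: C7 stays an amide, which the C9 hydroxyl does not capture under basic conditions, until that hydroxyl is acetylated. The reduction then has to tell a tertiary amide from an ester, which a hydrozirconation does.

Amide 11 is the ring-opened form of lactone 10, so in the backward sense the C7–O bond to the C9 oxygen is closed. This is the simplifying move: in 10 the aldehyde carbon and the carbinol oxygen are one functional group, a dihydroisocoumarin, which a single carbonylative event can assemble. The forward step has to open a benzo-fused δ-lactone with an amine nucleophile without disturbing C9.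

Lactone 10 is cut at three bonds along the C1–C2 edge: C2–C8, C1–C7 and C7–O. The pieces are aryl iodide 3, epoxide 8 and carbon monoxide 9. Cutting here turns a pentasubstituted arene into a tetrasubstituted one that simple electrophilic substitution provides, moves the stereocentre into a small fragment of known configuration, and brings in C7 at the carboxyl level. The forward reaction is a Catellani relay ended by carbonylation. It has to alkylate the single ortho C–H (C2) with the CH2 end of 8, then carbonylate the ipso carbon C1 and let the C9 alkoxide close the ring.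

Iodide 3 is cut at C1–I to arene 2, and 2 at its two acetal O–C bonds to 2-methoxyhydroquinone 1. The iodination has to pick the position para to the methoxy group and ortho to one acetal oxygen over the crowded position between two oxygens, and must run without acid.

Epoxide 8 is traced through chlorohydrin 7 to (R)-epichlorohydrin 5 and the Grignard reagent 6 made from 1-bromodecane 4. The bond cut joins the decyl chain to the unsubstituted epoxide carbon of 5. The stereocentre is bought, not made, and is never a reacting centre, so the forward steps only need regioselective opening at CH2 and reclosure onto the chloromethyl carbon.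

## Alternatives that were turned down

Alternative 1: Biomimetic aldol aromatisation of a diketo-dioxinone.
- Disconnection: the benzene ring is opened at C1–C2, back to the open-chain 6-[(6R)-6-{[tert-butyl(dimethyl)silyl]oxy}-2,4-dioxoheptadecyl]-2,2-dimethyl-4H-1,3-dioxin-4-one A1. Its dioxinone hides C7 and the C6 oxygen, and its chain holds the C4 and C2 ketones and the silylated C9 carbinol.
- Forward key step: mild base would let the dioxinone α-carbon (C1) add to the C2 ketone. Loss of water and enolisation of the C4 carbonyl would then give 5-[(2R)-2-{[tert-butyl(dimethyl)silyl]oxy}tridecyl]-7-hydroxy-2,2-dimethyl-4H-1,3-benzodioxin-4-one A2.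
- For it: this aromatisation is metal-free, only one six-membered aldol is possible, and C7 arrives at the carboxyl level next to the arm. On the dependability of the key step it is stronger than the chosen route.
- Against it: A2 is a resorcylate with oxygen only at C4 and C6. C3 carries hydrogen and C4 a free hydroxyl. The C3 oxygen would have to be added after the ring is built, in competition with C5; both positions are activated by the two oxygens and C3 is the one hindered by the arm. That means halogenation or metalation, hydroxylation and C4 O-methylation on top of the reduction of the dioxinone and the silyl-to-acetyl exchange, which meets the same lactol problem. A1 also needs a linear series of acylations on enolisable polycarbonyl compounds.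
- Comparison: the chosen route starts from an arene with all three ring oxygens already in place and puts its risk into one C–C-forming cascade. It has fewer corrective steps but a less certain key step.

Alternative 2: Cyclobutenone ring expansion to the isochroman hydroquinone.
- Disconnection: the arene is cut at C1–C6 and traced to 4-hydroxy-3-methoxy-4-[(2R)-2-undecyl-3,6-dihydro-2H-pyran-4-yl]cyclobut-2-en-1-one A3. The dihydropyran ring already contains C2, C1, C7, the ring oxygen, C9 and C8.
- Forward key step: heating A3 would open the four-membered ring to a dienylketene. Its 6π closure forms C1–C6, and enolisation would give (3R)-6-methoxy-3-undecylisochromane-5,8-diol A4.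
- For it: the step is purely thermal, and the cyclobutenone fixes the hydroquinone pattern (OH at C3 and C6, OMe at C4, H at C5) without ambiguity. On regiochemical certainty it is stronger than the chosen route, whose key step depends on a hindered C–H palladation.
- Against it: in A4 the C7 carbon is a benzylic ether CH2. The hydroquinone would have to be protected first, since an oxidant would otherwise take it to the quinone. C7 would then be oxidised to the lactone or lactol level, and the ring opened and acetylated as in the chosen endgame. A3 also needs a chiral dihydropyranyl metal reagent, itself several steps from the epoxide, and a monosubstituted cyclobutenedione.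
- Comparison: this route is longer both before and after its key step. The chosen route takes C7 from carbon monoxide at the right oxidation level and builds the lactone directly from two simple fragments.

Alternative 3: Siloxyfuran–ynal Diels–Alder reaction that builds the whole arene.
- Disconnection: two ring bonds, C2–C3 and C1–C6, are cut. The pieces are tert-butyl[(4-methoxyfuran-2-yl)oxy]dimethylsilane A5 (C3 to C6, with the methoxy group on C4 and the silyloxy group on C6) and (5R)-1-oxohexadec-2-yn-5-yl acetate A6 (C1≡C2, with the formyl group on C1 and the arm on C2).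
- Forward key step: [4+2] addition of A5 across the triple bond of A6, with the unsubstituted furan α-carbon bonding to the β-carbon of the ynal. Opening of the oxanorbornadiene at the C6–O bridge bond and tautomerisation would give (2R)-1-[3-(tert-butyldimethylsilyloxy)-2-formyl-6-hydroxy-5-methoxyphenyl]tridecan-2-yl acetate A7.
- For it: A7 carries every substituent, aldehyde and acetate included, and is one desilylation from 14. On convergence and step economy this alternative is clearly stronger than the chosen route.
- Against it: in A6 the C8 methylene is propargylic, γ to the aldehyde and β to the acetate, so isomerisation to an allenal and loss of acetic acid to a conjugated enynal are easy. A β-alkylated ynal is a slow dienophile. A5 is a strong carbon nucleophile that can add to the aldehyde carbonyl (vinylogous Mukaiyama aldol) or stop after conjugate addition, and Lewis acid acceleration favours these paths. The bridge must also open in one direction only, and a failed cycloaddition destroys the chiral fragment.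
- Comparison: the chosen route is several steps longer. In return it keeps the stereocentre in robust intermediates (epoxide 8, lactone 10), its regiochemistry is set by the substitution pattern instead of by polarisation, and each elementary step of its cascade has a close precedent.

Key step: step 5

Remark: the catalyst composition and the CO partial pressure named for step 5 are a reasoned starting point for this proposal, not established values.

## Route

Step 1
Reactants: 1 2-methoxyhydroquinone (2-methoxybenzene-1,4-diol)
Product: 2 2-methoxy-1,4-bis(methoxymethoxy)benzene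
Conditions: MOMCl (3 equiv), i-Pr2NEt (4 equiv), CH2Cl2, 0 °C → rt, Ar
Reagents that add atoms: chloromethyl methyl ether, COCCl
Why: Williamson-type O-alkylation of both phenols with a reactive α-chloro ether under amine base; the inert atmosphere keeps the hydroquinone from oxidising before it is capped.

Step 2
Reactants: 2 2-methoxy-1,4-bis(methoxymethoxy)benzene
Product: 3 1-iodo-4-methoxy-2,5-bis(methoxymethoxy)benzene
Conditions: NIS (1.05 equiv), MeCN, 0 °C → rt, dark
Reagents that add atoms: N-iodosuccinimide, O=C1CCC(=O)N1I
Why: Electrophilic aromatic iodination; the carbon para to the methoxy group and ortho to one acetal oxygen is doubly activated and open, the other doubly activated carbon is wedged between two alkoxy groups, and the third free carbon is activated by one oxygen only. The acid-free medium spares the acetals.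

Step 3
Reactants: 4 1-bromodecane; 5 (R)-epichlorohydrin
Product: 7 (2R)-1-chlorotridecan-2-ol, via decylmagnesium bromide 6 (not isolated)
Conditions: Mg, THF, rt → 40 °C; then CuI (10 mol %), 5, THF, −40 → −20 °C; aq. NH4Cl
Reagents that add atoms: none
Why: Copper-catalysed Grignard opening of an epoxide at its unsubstituted carbon, which is faster than displacement of the chloride. The stereocentre of 5 is not a reacting centre and keeps its arrangement; the descriptor stays R because the chloromethyl group outranks the new alkyl chain.

Step 4
Reactants: 7 (2R)-1-chlorotridecan-2-ol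
Product: 8 (2R)-2-undecyloxirane
Conditions: NaOH (powdered, 3 equiv), Et2O, rt
Reagents that add atoms: none
Why: Intramolecular Williamson etherification; the alkoxide displaces the primary chloride, no bond to the stereocentre is broken, and the R configuration is carried over.

Step 5
Reactants: 3 1-iodo-4-methoxy-2,5-bis(methoxymethoxy)benzene; 8 (2R)-2-undecyloxirane; 9 carbon monoxide
Product: 10 (3R)-6-methoxy-5,8-bis(methoxymethoxy)-3-undecylisochroman-1-one
Conditions: Pd(OAc)2 (10 mol %), XPhos (20 mol %), potassium 5-norbornene-2-carboxylate (50 mol %), K2CO3 (2 equiv), 8 (3 equiv), CO (9, ca. 0.1 atm in Ar), NMP, 70 °C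
Reagents that add atoms: none
Why: Proposed new method: zerovalent palladium formed from Pd(OAc)2 and XPhos should insert into the C1–I bond of 3, the norbornene cocatalyst should insert into the aryl–palladium bond, and base-assisted metalation of C2–H, the only ortho hydrogen, should give the five-membered aryl–norbornyl palladacycle of divalent palladium. SN2-type oxidative addition of the CH2 end of epoxide 8 (directly or through its iodohydrin alkoxide) should give tetravalent palladium, and reductive elimination then forms C2–C8 with the C9 alkoxide carried along; only the CH2 carbon reacts, so no stereocentre is created and the R centre of 8 passes on unchanged. With C2 and C6 both substituted the norbornene unit is expelled by β-carbon elimination, CO inserts into the C1–palladium bond (C1–C7), and the C9 alkoxide attacks the acylpalladium in a 6-exo-trig acyl substitution that closes the δ-lactone (C7–O) and returns zerovalent palladium. The closest known reaction types are the Catellani ortho-alkylation of aryl iodides with epoxides, ended by Heck coupling or by C–O ring closure, and the palladium-catalysed carbonylative lactonisation of 2-(2-halophenyl)ethanols; their merger with CO as the ipso terminator is the new element. Regiochemistry is fixed by the substrate: the C6 OMOM group blocks the second ortho position and provides the ortho effect that drives norbornene loss, so only mono-alkylation at C2 can occur. The step needs norbornene insertion to come before CO insertion at the first arylpalladium stage and CO insertion to outrun C–O reductive elimination to the dihydrobenzofuran at the last; a low CO pressure, an excess of epoxide and the absence of any other nucleophile (an aroylpalladium formed too early can only revert by decarbonylation) are meant to secure this.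

Step 6
Reactants: 10 (3R)-6-methoxy-5,8-bis(methoxymethoxy)-3-undecylisochroman-1-one
Product: 11 2-[(2R)-2-hydroxytridecyl]-N,4-dimethoxy-3,6-bis(methoxymethoxy)-N-methylbenzamide
Conditions: MeNH(OMe)·HCl (3 equiv), AlMe3 (3 equiv), CH2Cl2, 0 → 40 °C; aq. potassium sodium tartrate
Reagents that add atoms: N,O-dimethylhydroxylamine hydrochloride, CNOC.Cl
Why: Weinreb aminolysis of a lactone with an aluminium amide; the oxophilic aluminium activates the lactone carbonyl and holds the released C9 alkoxide, and C9 is not a reacting centre. Crude 11 is taken on at once so that it cannot relactonise.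

Step 7
Reactants: 11 2-[(2R)-2-hydroxytridecyl]-N,4-dimethoxy-3,6-bis(methoxymethoxy)-N-methylbenzamide
Product: 12 (2R)-1-{5-methoxy-2-[methoxy(methyl)carbamoyl]-3,6-bis(methoxymethoxy)phenyl}tridecan-2-yl acetate
Conditions: Ac2O, pyridine, DMAP (cat.), CH2Cl2, 0 °C → rt
Reagents that add atoms: acetic anhydride, CC(=O)OC(C)=O
Why: DMAP-catalysed O-acylation of the only free hydroxyl; the reaction is at oxygen, so C9 keeps its configuration, and the basic medium gives no chance for acid-catalysed relactonisation.

Step 8
Reactants: 12 (2R)-1-{5-methoxy-2-[methoxy(methyl)carbamoyl]-3,6-bis(methoxymethoxy)phenyl}tridecan-2-yl acetate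
Product: 13 (2R)-1-[2-formyl-5-methoxy-3,6-bis(methoxymethoxy)phenyl]tridecan-2-yl acetate
Conditions: Cp2Zr(H)Cl (1.5 equiv), THF, rt, 20 min; then silica gel/H2O
Reagents that add atoms: none
Why: Hydrozirconation of the amide carbonyl by Cp2Zr(H)Cl gives a zirconated hemiaminal that releases the aldehyde only on work-up, so over-reduction is excluded. Tertiary and N-methoxy-N-methyl amides react faster than esters with this reagent, which is why the acetate should survive.

Step 9
Reactants: 13 (2R)-1-[2-formyl-5-methoxy-3,6-bis(methoxymethoxy)phenyl]tridecan-2-yl acetate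
Product: 14 (2R)-1-(2-formyl-3,6-dihydroxy-5-methoxyphenyl)tridecan-2-yl acetate
Conditions: TFA/CH2Cl2 (1:5), 0 °C, Ar; aq. NaHCO3 work-up
Reagents that add atoms: none
Why: Acid-catalysed cleavage of the two aryl methoxymethyl acetals through oxocarbenium ions; anhydrous acid offers no nucleophile for acyl cleavage, so the secondary acetate and the methyl ether should stay. The inert atmosphere protects the liberated hydroquinone.

## Compound list

1 | 2-methoxyhydroquinone (2-methoxybenzene-1,4-diol) | COc1cc(O)ccc1O | starting material
2 | 2-methoxy-1,4-bis(methoxymethoxy)benzene | COc1cc(OCOC)ccc1OCOC | intermediate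
3 | 1-iodo-4-methoxy-2,5-bis(methoxymethoxy)benzene | COCOc1cc(OC)c(OCOC)cc1I | intermediate
4 | 1-bromodecane | CCCCCCCCCCBr | starting material
5 | (R)-epichlorohydrin, (2R)-2-(chloromethyl)oxirane | ClC[C@H]1CO1 | starting material
6 | decylmagnesium bromide | CCCCCCCCCC[Mg]Br | intermediate (not isolated)
7 | (2R)-1-chlorotridecan-2-ol | CCCCCCCCCCC[C@@H](O)CCl | intermediate
8 | (2R)-2-undecyloxirane | CCCCCCCCCCC[C@@H]1CO1 | intermediate
9 | carbon monoxide | [C-]#[O+] | starting material
10 | (3R)-6-methoxy-5,8-bis(methoxymethoxy)-3-undecylisochroman-1-one | CCCCCCCCCCC[C@@H]1Cc2c(OCOC)c(OC)cc(OCOC)c2C(=O)O1 | intermediate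
11 | 2-[(2R)-2-hydroxytridecyl]-N,4-dimethoxy-3,6-bis(methoxymethoxy)-N-methylbenzamide | CCCCCCCCCCC[C@@H](O)Cc1c(OCOC)c(OC)cc(OCOC)c1C(=O)N(C)OC | intermediate
12 | (2R)-1-{5-methoxy-2-[methoxy(methyl)carbamoyl]-3,6-bis(methoxymethoxy)phenyl}tridecan-2-yl acetate | CCCCCCCCCCC[C@H](Cc1c(OCOC)c(OC)cc(OCOC)c1C(=O)N(C)OC)OC(C)=O | intermediate
13 | (2R)-1-[2-formyl-5-methoxy-3,6-bis(methoxymethoxy)phenyl]tridecan-2-yl acetate | CCCCCCCCCCC[C@H](Cc1c(OCOC)c(OC)cc(OCOC)c1C=O)OC(C)=O | intermediate
14 | (2R)-1-(2-formyl-3,6-dihydroxy-5-methoxyphenyl)tridecan-2-yl acetate | CCCCCCCCCCC[C@H](Cc1c(O)c(OC)cc(O)c1C=O)OC(C)=O | target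

## Step count and least certain steps

Total step count: 9. Longest linear sequence: 7 steps (1 → 2 → 3 → 10 → 11 → 12 → 13 → 14; the arm 4 → 7 → 8 → 10 → 14 is equally long).

**Step 5 (key step, proposed new method).** Three processes may divert it:
- carbonylation too early, by CO insertion into the first arylpalladium species or into the palladacycle before the epoxide has reacted, together with catalyst deactivation by CO;
- slow palladation of C2–H next to the C3 OMOM group, which leaves the aryl–norbornyl palladium intermediate open to other pathways;
- C–O reductive elimination to the dihydrobenzofuran if too little CO is present.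

The fallback uses directed ortho-metalation, where the flanking C3 oxygen helps instead of hindering. It sets out from 3 and 8 and comes back at 13. Iodine–lithium exchange on 3 (n-BuLi, THF, −78 °C) and quenching with Et2NCOCl should give N,N-diethyl-4-methoxy-2,5-bis(methoxymethoxy)benzamide F1. Deprotonation with s-BuLi/TMEDA (THF, −78 °C) at C2–H, between the amide and the C3 acetal oxygen, followed by BF3·OEt2-assisted opening of 8 at its CH2 end, should give N,N-diethyl-2-[(2R)-2-hydroxytridecyl]-4-methoxy-3,6-bis(methoxymethoxy)benzamide F2. Acetylation (Ac2O, pyridine, DMAP) should give (2R)-1-[2-(diethylcarbamoyl)-5-methoxy-3,6-bis(methoxymethoxy)phenyl]tridecan-2-yl acetate F3, and reduction of the tertiary amide with Cp2Zr(H)Cl leads to 13.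

**Step 6.** Attack at the lactone carbonyl, which is flanked on both sides, may be slow. The hydroxy amide may relactonise with loss of the amine during work-up. The chloroaluminium species may also cleave the chelating C6 acetal. The fallback sets out from 10 and comes back at 13 without an amide. Reduction with i-Bu2AlH (CH2Cl2, −78 °C) should give the lactol (3R)-6-methoxy-5,8-bis(methoxymethoxy)-3-undecylisochroman-1-ol F4. Wittig methylenation of its open hydroxy aldehyde form (Ph3PCH3Br, KOt-Bu, THF) should give (2R)-1-[2-ethenyl-5-methoxy-3,6-bis(methoxymethoxy)phenyl]tridecan-2-ol F5. Acetylation should give (2R)-1-[2-ethenyl-5-methoxy-3,6-bis(methoxymethoxy)phenyl]tridecan-2-yl acetate F6, and Lemieux–Johnson cleavage (OsO4 cat., NaIO4, 2,6-lutidine, dioxane/H2O) unveils the aldehyde of 13.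

**Step 8.** The twisted amide with two ortho substituents may react slowly. The excess reagent and longer times then needed could lead to reduction or cleavage of the acetate. The fallback sets out from 10 and comes back at 13 through the alcohol oxidation level. LiAlH4 (THF, 0 °C) should give the diol (2R)-1-[2-(hydroxymethyl)-5-methoxy-3,6-bis(methoxymethoxy)phenyl]tridecan-2-ol F7. Selective silylation of the primary benzylic hydroxyl (TBSCl, imidazole, DMF, 0 °C) should give (2R)-1-[2-({[tert-butyl(dimethyl)silyl]oxy}methyl)-5-methoxy-3,6-bis(methoxymethoxy)phenyl]tridecan-2-ol F8. Acetylation should give (2R)-1-[2-({[tert-butyl(dimethyl)silyl]oxy}methyl)-5-methoxy-3,6-bis(methoxymethoxy)phenyl]tridecan-2-yl acetate F9. Desilylation with HF·pyridine (THF, 0 °C) should give (2R)-1-[2-(hydroxymethyl)-5-methoxy-3,6-bis(methoxymethoxy)phenyl]tridecan-2-yl acetate F10, and oxidation of the benzylic alcohol (MnO2, CH2Cl2, or Dess–Martin periodinane) gives 13.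

**Step 9.** The methoxymethyl cation may alkylate the electron-rich C5 position. The aldehyde may enter condensation chemistry with the released formaldehyde. The free hydroquinone may be oxidised by air to the quinone. The fallback moves the acidic step to the lactone stage, where methanol can serve as solvent and cation trap, and ends with a fluoride deprotection. It sets out from 10 and comes back at 14.
- HCl/MeOH should give (3R)-5,8-dihydroxy-6-methoxy-3-undecylisochroman-1-one F11.
- Silylation (TBSOTf, 2,6-lutidine, CH2Cl2) should give (3R)-5,8-bis{[tert-butyl(dimethyl)silyl]oxy}-6-methoxy-3-undecylisochroman-1-one F12.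
- Aminolysis as in step 6 should give 3,6-bis{[tert-butyl(dimethyl)silyl]oxy}-2-[(2R)-2-hydroxytridecyl]-N,4-dimethoxy-N-methylbenzamide F13.
- Acetylation as in step 7 should give (2R)-1-{3,6-bis{[tert-butyl(dimethyl)silyl]oxy}-5-methoxy-2-[methoxy(methyl)carbamoyl]phenyl}tridecan-2-yl acetate F14.
- Reduction with Cp2Zr(H)Cl as in step 8 should give (2R)-1-{3,6-bis{[tert-butyl(dimethyl)silyl]oxy}-2-formyl-5-methoxyphenyl}tridecan-2-yl acetate F15.
- HF·pyridine (THF, 0 °C, Ar) then frees both phenols to give 14.

## Further compounds

F1 | step 5 | N,N-diethyl-4-methoxy-2,5-bis(methoxymethoxy)benzamide | CCN(CC)C(=O)c1cc(OCOC)c(OC)cc1OCOC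
F2 | step 5 | N,N-diethyl-2-[(2R)-2-hydroxytridecyl]-4-methoxy-3,6-bis(methoxymethoxy)benzamide | CCCCCCCCCCC[C@@H](O)Cc1c(OCOC)c(OC)cc(OCOC)c1C(=O)N(CC)CC
F3 | step 5 | (2R)-1-[2-(diethylcarbamoyl)-5-methoxy-3,6-bis(methoxymethoxy)phenyl]tridecan-2-yl acetate | CCCCCCCCCCC[C@H](Cc1c(OCOC)c(OC)cc(OCOC)c1C(=O)N(CC)CC)OC(C)=O
F4 | step 6 | (3R)-6-methoxy-5,8-bis(methoxymethoxy)-3-undecylisochroman-1-ol (both C1 epimers) | CCCCCCCCCCC[C@@H]1Cc2c(OCOC)c(OC)cc(OCOC)c2C(O)O1
F5 | step 6 | (2R)-1-[2-ethenyl-5-methoxy-3,6-bis(methoxymethoxy)phenyl]tridecan-2-ol | CCCCCCCCCCC[C@@H](O)Cc1c(OCOC)c(OC)cc(OCOC)c1C=C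
F6 | step 6 | (2R)-1-[2-ethenyl-5-methoxy-3,6-bis(methoxymethoxy)phenyl]tridecan-2-yl acetate | CCCCCCCCCCC[C@H](Cc1c(OCOC)c(OC)cc(OCOC)c1C=C)OC(C)=O
F7 | step 8 | (2R)-1-[2-(hydroxymethyl)-5-methoxy-3,6-bis(methoxymethoxy)phenyl]tridecan-2-ol | CCCCCCCCCCC[C@@H](O)Cc1c(OCOC)c(OC)cc(OCOC)c1CO
F8 | step 8 | (2R)-1-[2-({[tert-butyl(dimethyl)silyl]oxy}methyl)-5-methoxy-3,6-bis(methoxymethoxy)phenyl]tridecan-2-ol | CCCCCCCCCCC[C@@H](O)Cc1c(OCOC)c(OC)cc(OCOC)c1CO[Si](C)(C)C(C)(C)C
F9 | step 8 | (2R)-1-[2-({[tert-butyl(dimethyl)silyl]oxy}methyl)-5-methoxy-3,6-bis(methoxymethoxy)phenyl]tridecan-2-yl acetate | CCCCCCCCCCC[C@H](Cc1c(OCOC)c(OC)cc(OCOC)c1CO[Si](C)(C)C(C)(C)C)OC(C)=O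
F10 | step 8 | (2R)-1-[2-(hydroxymethyl)-5-methoxy-3,6-bis(methoxymethoxy)phenyl]tridecan-2-yl acetate | CCCCCCCCCCC[C@H](Cc1c(OCOC)c(OC)cc(OCOC)c1CO)OC(C)=O
F11 | step 9 | (3R)-5,8-dihydroxy-6-methoxy-3-undecylisochroman-1-one | CCCCCCCCCCC[C@@H]1Cc2c(O)c(OC)cc(O)c2C(=O)O1
F12 | step 9 | (3R)-5,8-bis{[tert-butyl(dimethyl)silyl]oxy}-6-methoxy-3-undecylisochroman-1-one | CCCCCCCCCCC[C@@H]1Cc2c(O[Si](C)(C)C(C)(C)C)c(OC)cc(O[Si](C)(C)C(C)(C)C)c2C(=O)O1
F13 | step 9 | 3,6-bis{[tert-butyl(dimethyl)silyl]oxy}-2-[(2R)-2-hydroxytridecyl]-N,4-dimethoxy-N-methylbenzamide | CCCCCCCCCCC[C@@H](O)Cc1c(O[Si](C)(C)C(C)(C)C)c(OC)cc(O[Si](C)(C)C(C)(C)C)c1C(=O)N(C)OC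
F14 | step 9 | (2R)-1-{3,6-bis{[tert-butyl(dimethyl)silyl]oxy}-5-methoxy-2-[methoxy(methyl)carbamoyl]phenyl}tridecan-2-yl acetate | CCCCCCCCCCC[C@H](Cc1c(O[Si](C)(C)C(C)(C)C)c(OC)cc(O[Si](C)(C)C(C)(C)C)c1C(=O)N(C)OC)OC(C)=O
F15 | step 9 | (2R)-1-{3,6-bis{[tert-butyl(dimethyl)silyl]oxy}-2-formyl-5-methoxyphenyl}tridecan-2-yl acetate | CCCCCCCCCCC[C@H](Cc1c(O[Si](C)(C)C(C)(C)C)c(OC)cc(O[Si](C)(C)C(C)(C)C)c1C=O)OC(C)=O
A1 | alternative 1 | 6-[(6R)-6-{[tert-butyl(dimethyl)silyl]oxy}-2,4-dioxoheptadecyl]-2,2-dimethyl-4H-1,3-dioxin-4-one | CCCCCCCCCCC[C@H](CC(=O)CC(=O)CC1=CC(=O)OC(C)(C)O1)O[Si](C)(C)C(C)(C)C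
A2 | alternative 1 | 5-[(2R)-2-{[tert-butyl(dimethyl)silyl]oxy}tridecyl]-7-hydroxy-2,2-dimethyl-4H-1,3-benzodioxin-4-one | CCCCCCCCCCC[C@H](Cc1cc(O)cc2OC(C)(C)OC(=O)c12)O[Si](C)(C)C(C)(C)C
A3 | alternative 2 | 4-hydroxy-3-methoxy-4-[(2R)-2-undecyl-3,6-dihydro-2H-pyran-4-yl]cyclobut-2-en-1-one | CCCCCCCCCCC[C@@H]1CC(C2(O)C(OC)=CC2=O)=CCO1
A4 | alternative 2 | (3R)-6-methoxy-3-undecylisochromane-5,8-diol | CCCCCCCCCCC[C@@H]1Cc2c(O)c(OC)cc(O)c2CO1
A5 | alternative 3 | tert-butyl[(4-methoxyfuran-2-yl)oxy]dimethylsilane | COc1coc(O[Si](C)(C)C(C)(C)C)c1
A6 | alternative 3 | (5R)-1-oxohexadec-2-yn-5-yl acetate | CCCCCCCCCCC[C@H](CC#CC=O)OC(C)=O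
A7 | alternative 3 | (2R)-1-[3-(tert-butyldimethylsilyloxy)-2-formyl-6-hydroxy-5-methoxyphenyl]tridecan-2-yl acetate | CCCCCCCCCCC[C@H](Cc1c(O)c(OC)cc(O[Si](C)(C)C(C)(C)C)c1C=O)OC(C)=O
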